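**Plan**

- **Cuts:** (a) the ester bond between O3 and the 4-hydroxybenzoyl carbon. (b) The C3 carbinol goes back to a ketone, masked as its methyl enol ether. (c) C4–C4a, O1–C8a and O1–C2 are cut together, which splits ring C into an aryne (ring A) and an α-methoxycinnamaldehyde (C2, C3, C4, O1, ring B).
- **Enabling feature:** in ring A, the carbon holding the pyran oxygen (C8a–O1) and the carbon holding the benzylic methylene (C4a–C4) are direct neighbours. The oxygenated C5 stands on the other side of C4a. A 3-alkoxy-substituted aryne that takes up a carbonyl group delivers this contiguous 1,2,3-array.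
- **Forward order:** rings A and B and the benzoate ring are bought as benzyl ethers. Three steps give the silylaryl triflate and three give the enal. Their union closes ring C, the only ring made. Hydrolysis, reduction, acylation and global debenzylation follow.
- **Stereochemistry:** C2 is formed racemic. In the derived flavan-3-one it is epimerisable, and one catalyst-controlled transfer hydrogenation with dynamic kinetic resolution fixes C2 (R) and C3 (R) as the cis pair. No later step touches either centre.

Key step: step 7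

Remark: flavan numbering is used throughout (O1, C2, C3, C4, C4a, C5 to C8, C8a; ring A = benzo ring, ring B = catechol ring, ring C = pyran ring).

Assumption: the enantiomer of the RuCl(TsDPEN)(arene) catalyst that gives (2R,3R)-21 is used in step 9. The sense of induction is to be checked on 21 against the tetrabenzyl ether of natural (−)-epicatechin. Both mirror-image catalysts are equally accessible.

**Step 1**
Reactants: 1 3,5-bis(benzyloxy)phenol
Product: 2 3,5-bis(benzyloxy)phenyl N-isopropylcarbamate
Conditions: i-PrNCO, Et3N (cat.), CH2Cl2, rt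
Reagents that add atoms: isopropyl isocyanate, CC(C)N=C=O
Why: Base-catalysed addition of the phenol O–H across the isocyanate (carbamoylation) installs a strong ortho-directing group in a form that mild base can remove later.

**Step 2**
Reactants: 2 3,5-bis(benzyloxy)phenyl N-isopropylcarbamate
Product: 6 3,5-bis(benzyloxy)-2-(trimethylsilyl)phenyl N-isopropylcarbamate, via N-silyl carbamate 3 (not isolated), via aryllithium 4 (not isolated), via doubly silylated carbamate 5 (not isolated)
Conditions: TBSOTf, TMEDA, Et2O, 0 °C to rt; n-BuLi, TMEDA, −78 °C; TMSCl, −78 °C to rt; brief aq NaHSO4 work-up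
Reagents that add atoms: TMSCl, C[Si](C)(C)Cl; TBSOTf, CC(C)(C)[Si](C)(C)OS(=O)(=O)C(F)(F)F (silyl group present in 3, 4, 5 only); n-BuLi, [Li]CCCC (lithium present in 4 only)
Why: Directed ortho-metalation, in which transient N-silylation masks the acidic N–H and C2, flanked by the carbamate and a benzyloxy group, is the cooperatively activated site, so n-BuLi/TMEDA at −78 °C should lithiate there faster than at C4 or at the benzylic CH2 groups before TMSCl traps the anion.

**Step 3**
Reactants: 6 3,5-bis(benzyloxy)-2-(trimethylsilyl)phenyl N-isopropylcarbamate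
Product: 8 3,5-bis(benzyloxy)-2-(trimethylsilyl)phenyl trifluoromethanesulfonate, via silylphenol 7 (not isolated)
Conditions: DBU, Et2NH, MeCN, 40 °C; then PhNTf2, rt
Reagents that add atoms: N-phenylbis(trifluoromethanesulfonimide), O=S(=O)(N(c1ccccc1)S(=O)(=O)C(F)(F)F)C(F)(F)F
Why: DBU-induced E1cB fragmentation of the secondary carbamate, with Et2NH taking up the carbamoyl fragment as a urea, frees the phenoxide without any acid that could protodesilylate the electron-rich aryl silane, and O-sulfonylation by PhNTf2 follows in the same flask.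

**Step 4**
Reactants: 9 3,4-bis(benzyloxy)benzaldehyde; 10 methyl 2-(dimethoxyphosphoryl)-2-methoxyacetate
Product: 12 methyl (Z)-3-[3,4-bis(benzyloxy)phenyl]-2-methoxyprop-2-enoate, via sodium phosphonate carbanion 11 (not isolated)
Conditions: 10, NaH, THF, 0 °C; then 9, 0 °C to rt
Reagents that add atoms: NaH, [Na+].[H-] (sodium present in 11 only)
Why: Horner–Wadsworth–Emmons olefination of an aromatic aldehyde with a stabilised α-alkoxyphosphonate anion should favour the (Z)-acrylate with aryl trans to the ester, and the alkene geometry is not critical because this carbon becomes sp3 in step 7.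

**Step 5**
Reactants: 12 methyl (Z)-3-[3,4-bis(benzyloxy)phenyl]-2-methoxyprop-2-enoate
Product: 13 (Z)-3-[3,4-bis(benzyloxy)phenyl]-2-methoxyprop-2-en-1-ol
Conditions: i-Bu2AlH (2.5 equiv), CH2Cl2, −78 °C; aq potassium sodium tartrate
Reagents that add atoms: none
Why: 1,2-Reduction of the conjugated ester by i-Bu2AlH (two hydride transfers) stops at the allylic alcohol, and the tartrate work-up stays non-acidic so the enol ether survives.

**Step 6**
Reactants: 13 (Z)-3-[3,4-bis(benzyloxy)phenyl]-2-methoxyprop-2-en-1-ol
Product: 14 (Z)-3-[3,4-bis(benzyloxy)phenyl]-2-methoxyprop-2-enal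
Conditions: MnO2 (activated, excess), CH2Cl2, rt
Reagents that add atoms: none
Why: Chemoselective MnO2 oxidation of a cinnamyl-type allylic alcohol under neutral heterogeneous conditions stops at the aldehyde and leaves the enol ether and the benzyl ethers alone.

**Step 7**
Reactants: 8 3,5-bis(benzyloxy)-2-(trimethylsilyl)phenyl trifluoromethanesulfonate; 14 (Z)-3-[3,4-bis(benzyloxy)phenyl]-2-methoxyprop-2-enal
Product: 18 rac-5,7-bis(benzyloxy)-2-[3,4-bis(benzyloxy)phenyl]-3-methoxy-2H-chromene, via aryne 15 (not isolated), via benzoxete 16 (not isolated), via ortho-quinone methide 17 (not isolated)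
Conditions: CsF (3 equiv), 14 (1.5 equiv), 4 Å molecular sieves, MeCN/THF (1:1), 40 °C, 8 added over 4 h
Reagents that add atoms: none
Why: Fluoride strikes silicon in 8 and triflate departs to give aryne 15, the carbonyl oxygen of 14 adds to the aryne carbon that lies away from the flanking benzyloxy group, the aryl anion so formed next to that group collapses onto the activated carbonyl carbon to give benzoxete 16 (formal [2+2]), and 4π ring opening cleaves the former C=O σ bond to give ortho-quinone methide 17. Ring C then closes by a thermal disrotatory oxa-6π electrocyclisation of the O1=C8a–C4a=C4–C3=C2 array in its s-cis rotamer, which forms O1–C2 and gives ring A its aromaticity back. The closest known reaction type is this same annulation of arynes from ortho-silylaryl triflates with α,β-unsaturated aldehydes, cinnamaldehydes among them, to 2H-chromenes, here applied to an enal that bears an α-methoxy group. The regioselectivity needed (O1 to C8a, C4 to C4a) is secured by the σ-withdrawing benzyloxy group beside the triple bond, which distorts the aryne so that nucleophiles enter at the remote carbon and negative charge builds up next to oxygen, and the same group crowds the alkenyl arm of 17 over to the carbonyl side, the geometry from which closure is possible. Chemoselectivity for C=O over C=C is expected because the enol ether double bond of 14 is trisubstituted and deactivated by the formyl group while the donor aryl ring raises the electron density on the carbonyl oxygen, and slow addition of 8 to an excess of 14 keeps the aryne from consuming 17 or 18. C2, the only new stereocentre, arises from the planar achiral 17 with no controlling element, so 18 is racemic, which costs nothing because C2 becomes epimerisable in step 8 and is fixed in step 9.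

**Step 8**
Reactants: 18 rac-5,7-bis(benzyloxy)-2-[3,4-bis(benzyloxy)phenyl]-3-methoxy-2H-chromene
Product: 19 rac-5,7-bis(benzyloxy)-2-[3,4-bis(benzyloxy)phenyl]chroman-3-one
Conditions: 1 M aq HCl/THF (1:4), rt, argon
Reagents that add atoms: water, O
Why: Acid-catalysed enol ether hydrolysis (protonation at C4, hydration of the C3 oxocarbenium ion, loss of methanol) is far faster than any cleavage of aryl benzyl ethers and leads to an O-benzylated flavan-3-one, a ketone type that can be isolated.

**Step 9**
Reactants: 19 rac-5,7-bis(benzyloxy)-2-[3,4-bis(benzyloxy)phenyl]chroman-3-one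
Product: 21 (2R,3R)-5,7-bis(benzyloxy)-2-[3,4-bis(benzyloxy)phenyl]chroman-3-ol, via achiral enol 20 (not isolated)
Conditions: RuCl(TsDPEN)(p-cymene) (2 mol %, used as whichever enantiomer delivers the (2R,3R) alcohol), HCO2H/Et3N (1:1), CH2Cl2, 35 °C, argon
Reagents that add atoms: none
Why: Noyori–Ikariya asymmetric transfer hydrogenation run as a dynamic kinetic resolution, a reaction type established for configurationally labile α-substituted cyclic ketones: C2–H, acidified by the ketone, ring B and O1, interconverts the enantiomers of 19 through enol 20 in the amine-buffered medium, the catalyst should seat the slim C4H2/ring A flank under its η6-arene and the bulky C2 flank in the open sector and so, as the appropriate enantiomer, hand hydride to the Si face of C3 (3R), and only (2R)-19 offers that face anti to its C2 aryl group, so the fast-reacting enantiomer drains the pool to the cis-(2R,3R) alcohol while loss of CO2 makes the reduction irreversible.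

**Step 10**
Reactants: 21 (2R,3R)-5,7-bis(benzyloxy)-2-[3,4-bis(benzyloxy)phenyl]chroman-3-ol; 22 4-(benzyloxy)benzoic acid
Product: 23 (2R,3R)-5,7-bis(benzyloxy)-2-[3,4-bis(benzyloxy)phenyl]chroman-3-yl 4-(benzyloxy)benzoate
Conditions: DCC, DMAP, CH2Cl2, 0 °C to rt
Reagents that add atoms: none
Why: Steglich esterification is the usual way to acylate the axial C3 hydroxyl group of O-benzylated cis-flavan-3-ols, forms the bond at oxygen with retention at C3 and leaves C2 untouched.

**Step 11**
Reactants: 23 (2R,3R)-5,7-bis(benzyloxy)-2-[3,4-bis(benzyloxy)phenyl]chroman-3-yl 4-(benzyloxy)benzoate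
Product: 24 (2R,3R)-2-(3,4-dihydroxyphenyl)-5,7-dihydroxychroman-3-yl 4-hydroxybenzoate
Conditions: H2 (1 atm), Pd(OH)2/C, THF/MeOH (1:1), rt
Reagents that add atoms: none
Why: Catalytic hydrogenolysis of the five aryl benzyl ethers under neutral conditions at ambient pressure is much faster than cleavage of the cyclic C2–O1 benzylic bond or of the secondary ester, so both stereocentres persist.

**Compound list**

1 | 3,5-bis(benzyloxy)phenol | Oc1cc(OCc2ccccc2)cc(OCc2ccccc2)c1 | starting material
2 | 3,5-bis(benzyloxy)phenyl N-isopropylcarbamate | CC(C)NC(=O)Oc1cc(OCc2ccccc2)cc(OCc2ccccc2)c1 | intermediate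
3 | 3,5-bis(benzyloxy)phenyl N-(tert-butyldimethylsilyl)-N-isopropylcarbamate (in situ) | CC(C)N(C(=O)Oc1cc(OCc2ccccc2)cc(OCc2ccccc2)c1)[Si](C)(C)C(C)(C)C | intermediate
4 | 2-lithio derivative of 3 (in situ) | CC(C)N(C(=O)Oc1cc(OCc2ccccc2)cc(OCc2ccccc2)c1[Li])[Si](C)(C)C(C)(C)C | intermediate
5 | 3,5-bis(benzyloxy)-2-(trimethylsilyl)phenyl N-(tert-butyldimethylsilyl)-N-isopropylcarbamate (in situ) | CC(C)N(C(=O)Oc1cc(OCc2ccccc2)cc(OCc2ccccc2)c1[Si](C)(C)C)[Si](C)(C)C(C)(C)C | intermediate
6 | 3,5-bis(benzyloxy)-2-(trimethylsilyl)phenyl N-isopropylcarbamate | CC(C)NC(=O)Oc1cc(OCc2ccccc2)cc(OCc2ccccc2)c1[Si](C)(C)C | intermediate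
7 | 3,5-bis(benzyloxy)-2-(trimethylsilyl)phenol (in situ, present as its amidinium phenoxide) | Oc1cc(OCc2ccccc2)cc(OCc2ccccc2)c1[Si](C)(C)C | intermediate
8 | 3,5-bis(benzyloxy)-2-(trimethylsilyl)phenyl trifluoromethanesulfonate | C[Si](C)(C)c1c(OCc2ccccc2)cc(OCc2ccccc2)cc1OS(=O)(=O)C(F)(F)F | intermediate
9 | 3,4-bis(benzyloxy)benzaldehyde | O=Cc1ccc(OCc2ccccc2)c(OCc2ccccc2)c1 | starting material
10 | methyl 2-(dimethoxyphosphoryl)-2-methoxyacetate | COC(=O)C(OC)P(=O)(OC)OC | starting material
11 | sodium salt of the carbanion of 10 (in situ) | [Na+].COC(=O)[C-](OC)P(=O)(OC)OC | intermediate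
12 | methyl (Z)-3-[3,4-bis(benzyloxy)phenyl]-2-methoxyprop-2-enoate | CO/C(C(=O)OC)=C\c1ccc(OCc2ccccc2)c(OCc2ccccc2)c1 | intermediate
13 | (Z)-3-[3,4-bis(benzyloxy)phenyl]-2-methoxyprop-2-en-1-ol | CO/C(CO)=C\c1ccc(OCc2ccccc2)c(OCc2ccccc2)c1 | intermediate
14 | (Z)-3-[3,4-bis(benzyloxy)phenyl]-2-methoxyprop-2-enal | CO/C(C=O)=C\c1ccc(OCc2ccccc2)c(OCc2ccccc2)c1 | intermediate
15 | 3,5-bis(benzyloxy)benzyne (in situ) | C1#CC(OCc2ccccc2)=CC(OCc2ccccc2)=C1 | intermediate
16 | rac-3,5-bis(benzyloxy)-2-[(Z)-2-[3,4-bis(benzyloxy)phenyl]-1-methoxyethenyl]-2H-benzo[b]oxete (in situ) | CO/C(=C\c1ccc(OCc2ccccc2)c(OCc2ccccc2)c1)C1Oc2cc(OCc3ccccc3)cc(OCc3ccccc3)c21 | intermediate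
17 | (6Z)-3,5-bis(benzyloxy)-6-[(2Z)-3-[3,4-bis(benzyloxy)phenyl]-2-methoxyprop-2-enylidene]cyclohexa-2,4-dien-1-one, alkenyl arm syn to the carbonyl oxygen (in situ) | O=C1C=C(OCc2ccccc2)C=C(OCc2ccccc2)/C1=C/C(OC)=C/c1ccc(OCc2ccccc2)c(OCc2ccccc2)c1 | intermediate
18 | rac-5,7-bis(benzyloxy)-2-[3,4-bis(benzyloxy)phenyl]-3-methoxy-2H-chromene | COC1=Cc2c(OCc3ccccc3)cc(OCc3ccccc3)cc2OC1c1ccc(OCc2ccccc2)c(OCc2ccccc2)c1 | intermediate
19 | rac-5,7-bis(benzyloxy)-2-[3,4-bis(benzyloxy)phenyl]chroman-3-one | O=C1Cc2c(OCc3ccccc3)cc(OCc3ccccc3)cc2OC1c1ccc(OCc2ccccc2)c(OCc2ccccc2)c1 | intermediate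
20 | 5,7-bis(benzyloxy)-2-[3,4-bis(benzyloxy)phenyl]-4H-chromen-3-ol, the achiral enol of 19 (in situ) | OC1=C(c2ccc(OCc3ccccc3)c(OCc3ccccc3)c2)Oc2cc(OCc3ccccc3)cc(OCc3ccccc3)c2C1 | intermediate
21 | (2R,3R)-5,7-bis(benzyloxy)-2-[3,4-bis(benzyloxy)phenyl]chroman-3-ol (tetra-O-benzyl-(−)-epicatechin) | O[C@@H]1Cc2c(OCc3ccccc3)cc(OCc3ccccc3)cc2O[C@@H]1c1ccc(OCc2ccccc2)c(OCc2ccccc2)c1 | intermediate
22 | 4-(benzyloxy)benzoic acid | O=C(O)c1ccc(OCc2ccccc2)cc1 | starting material
23 | (2R,3R)-5,7-bis(benzyloxy)-2-[3,4-bis(benzyloxy)phenyl]chroman-3-yl 4-(benzyloxy)benzoate | O=C(O[C@@H]1Cc2c(OCc3ccccc3)cc(OCc3ccccc3)cc2O[C@@H]1c1ccc(OCc2ccccc2)c(OCc2ccccc2)c1)c1ccc(OCc2ccccc2)cc1 | intermediate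
24 | (2R,3R)-2-(3,4-dihydroxyphenyl)-5,7-dihydroxychroman-3-yl 4-hydroxybenzoate (epicatechin 3-O-p-hydroxybenzoate) | O=C(O[C@@H]1Cc2c(O)cc(O)cc2O[C@@H]1c1ccc(O)c(O)c1)c1ccc(O)cc1 | target

**Step count**

Total step count: 11 (three steps to 8, three steps to 14, five steps from their union to 24).

Longest linear sequence: 8 steps (steps 1 to 3 and 7 to 11; the branch through steps 4 to 6 is equally long).

**Steps most likely to fail**

**Step 7.**
- *Risk:* the aryne may be drained by cycloaddition with the enol ether or styrene π systems of 14, or by attack on the first-formed quinone methide and chromene. Oxygen attack by the cross-conjugated aldehyde may also be too slow to compete.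
- *Fallback:* the same ortho-quinone methide is reached without an aryne, setting out from phenol 1 and enal 14. PhB(OH)2 and catalytic propionic acid in refluxing toluene, with azeotropic removal of water, should condense the aldehyde at the carbon ortho to the hydroxyl group. Both ortho positions of 1 are equivalent and the boron tether excludes the para position. The product is 5,7-bis(benzyloxy)-4-[(Z)-2-[3,4-bis(benzyloxy)phenyl]-1-methoxyethenyl]-2-phenyl-4H-1,3,2-benzodioxaborinine F1. On continued heating this heterocycle loses its boron unit by cycloreversion to give 17, which closes as before. The route is rejoined at 18.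

**Step 9.**
- *Risk:* epimerisation at C2 may lag behind reduction. Enantioface discrimination may be weak at a ketone that is not conjugated to an arene.
- *Fallback:* substrate-controlled reduction followed by classical resolution, setting out from 19. LiBH(s-Bu)3 in THF at −78 °C, whose bulky hydride arrives anti to the C2 aryl group, should give racemic cis-5,7-bis(benzyloxy)-2-[3,4-bis(benzyloxy)phenyl]chroman-3-ol F2. DCC/DMAP coupling with (S)-2-methoxy-2-phenylacetic acid turns it into the (2R,3R)-chroman-3-yl (S)-2-methoxy-2-phenylacetate F3 and the (2S,3S)-chroman-3-yl (S)-2-methoxy-2-phenylacetate F4. These are diastereomers and are separated by chromatography or crystallisation. LiOH in THF/MeOH/water cleaves F3, and the route is rejoined at 21.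

**Step 2.**
- *Risk:* benzylic deprotonation with subsequent Wittig rearrangement, anionic ortho-Fries migration of the carbamoyl group on warming, and protodesilylation of the very electron-rich aryl silane during the acidic work-up may all compete.
- *Fallback:* halogen–metal exchange and silyl migration replace deprotonation, setting out from 1. NBS in CH2Cl2 at −78 °C should brominate ortho to the free hydroxyl group to give 2-bromo-3,5-bis(benzyloxy)phenol F5. Hexamethyldisilazane in warm THF gives [2-bromo-3,5-bis(benzyloxy)phenoxy]trimethylsilane F6. n-BuLi in THF at −78 °C effects bromine–lithium exchange, much faster than any deprotonation, to [2,4-bis(benzyloxy)-6-(trimethylsilyloxy)phenyl]lithium F7. Its silyl group migrates from oxygen to carbon (retro-Brook rearrangement) to leave the lithium salt of 7. Tf2O added to the same flask gives the triflate, and the route is rejoined at 8.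

**Further compounds**

F1 | step 7 | 5,7-bis(benzyloxy)-4-[(Z)-2-[3,4-bis(benzyloxy)phenyl]-1-methoxyethenyl]-2-phenyl-4H-1,3,2-benzodioxaborinine (racemic) | CO/C(=C\c1ccc(OCc2ccccc2)c(OCc2ccccc2)c1)C1OB(c2ccccc2)Oc2cc(OCc3ccccc3)cc(OCc3ccccc3)c21
F2 | step 9 | racemic cis-5,7-bis(benzyloxy)-2-[3,4-bis(benzyloxy)phenyl]chroman-3-ol (both enantiomers drawn) | O[C@@H]1Cc2c(OCc3ccccc3)cc(OCc3ccccc3)cc2O[C@@H]1c1ccc(OCc2ccccc2)c(OCc2ccccc2)c1.O[C@H]1Cc2c(OCc3ccccc3)cc(OCc3ccccc3)cc2O[C@H]1c1ccc(OCc2ccccc2)c(OCc2ccccc2)c1
F3 | step 9 | (2R,3R)-5,7-bis(benzyloxy)-2-[3,4-bis(benzyloxy)phenyl]chroman-3-yl (S)-2-methoxy-2-phenylacetate | CO[C@H](C(=O)O[C@@H]1Cc2c(OCc3ccccc3)cc(OCc3ccccc3)cc2O[C@@H]1c1ccc(OCc2ccccc2)c(OCc2ccccc2)c1)c1ccccc1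
F4 | step 9 | (2S,3S)-5,7-bis(benzyloxy)-2-[3,4-bis(benzyloxy)phenyl]chroman-3-yl (S)-2-methoxy-2-phenylacetate | CO[C@H](C(=O)O[C@H]1Cc2c(OCc3ccccc3)cc(OCc3ccccc3)cc2O[C@H]1c1ccc(OCc2ccccc2)c(OCc2ccccc2)c1)c1ccccc1
F5 | step 2 | 2-bromo-3,5-bis(benzyloxy)phenol | Oc1cc(OCc2ccccc2)cc(OCc2ccccc2)c1Br
F6 | step 2 | [2-bromo-3,5-bis(benzyloxy)phenoxy]trimethylsilane | C[Si](C)(C)Oc1cc(OCc2ccccc2)cc(OCc2ccccc2)c1Br
F7 | step 2 | [2,4-bis(benzyloxy)-6-(trimethylsilyloxy)phenyl]lithium | C[Si](C)(C)Oc1cc(OCc2ccccc2)cc(OCc2ccccc2)c1[Li]
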